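**Retrosynthetic overview**
1. Platanetin 13 comes from its 7-O-MOM ether 12; the pyranone ring is closed last, on a finished A ring, and the phenyl ring is bought in.
2. Key disconnection C3–C4: the formyl carbon of aldehyde 10, as a carbene-derived acyl anion, is acylated by the neighbouring α-aryloxy ester carbonyl. Two carbonyl carbons are joined and the 3-hydroxy-4-pyranone forms at the right oxidation level.
3. O1–C2: mono-O-alkylation of the catechol-type 2-OH of aldehyde 8 with methyl α-bromophenylacetate 9.
4. C8–O: Teuber oxidation and reduction at the only free ring CH of 5; the 7-oxygen carries the single protecting group (MOM).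
5. C6–prenyl: nuclear C-prenylation of symmetric 2,4,6-trihydroxybenzaldehyde 1.

Assumption: the target SMILES has no stereocentre, so platanetin is achiral and no enantiomer has to be selected; the one stereocentre that appears on the way (in 10 and 11) is carried as the racemate and is erased in step 5.

**Step 1**
Reactants: 1 2,4,6-trihydroxybenzaldehyde; 2 prenyl bromide (1-bromo-3-methylbut-2-ene)
Product: 3 2,4,6-trihydroxy-3-(3-methylbut-2-en-1-yl)benzaldehyde
Conditions: DBU (1.0 equiv), THF, 0 °C to rt
Reagents that add atoms: prenyl bromide, CC(C)=CCBr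
Why: Nuclear C-prenylation of an acylphloroglucinol anion is a known reaction (modest yield, O- and di-alkylation as side products), and because 1 is symmetric C3 and C5 are equivalent, so only one mono-C-prenyl isomer can form; no stereocentre.

**Step 2**
Reactants: 3 2,4,6-trihydroxy-3-(3-methylbut-2-en-1-yl)benzaldehyde; 4 chloromethyl methyl ether
Product: 5 2,6-dihydroxy-4-(methoxymethoxy)-3-(3-methylbut-2-en-1-yl)benzaldehyde
Conditions: MOMCl (1.05 equiv), i-Pr2NEt (1.1 equiv), CH2Cl2, 0 °C
Reagents that add atoms: chloromethyl methyl ether, COCCl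
Why: Williamson-type MOM etherification with one equivalent of base goes to the 4-OH, the most acidic hydroxyl (para to the formyl group) and the only one not tied to the formyl group by hydrogen bonding, so the two ortho hydroxyls stay free; no stereocentre.

**Step 3**
Reactants: 5 2,6-dihydroxy-4-(methoxymethoxy)-3-(3-methylbut-2-en-1-yl)benzaldehyde; 6 potassium nitrosodisulfonate (Fremy's salt)
Product: 8 2,3,6-trihydroxy-4-(methoxymethoxy)-5-(3-methylbut-2-en-1-yl)benzaldehyde, via formyl hydroxyquinone 7 (not isolated)
Conditions: (KSO3)2NO (2.5 equiv), KH2PO4 buffer (pH 6–7)/acetone, 0 °C to rt; then aq. Na2S2O4, EtOAc, Ar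
Reagents that add atoms: potassium nitrosodisulfonate, [O]N(S(=O)(=O)[O-])S(=O)(=O)[O-].[K+].[K+]
Why: Teuber oxidation puts oxygen on C5 of 5, the only unsubstituted ring carbon, which is para to the 2-OH and ortho to the 6-OH, so the p-quinone and o-quinone pathways give the same hydroxyquinone 7, which dithionite reduces to the hydroquinone; the near-neutral medium spares the MOM acetal, the aldehyde and the prenyl alkene; no stereocentre.

**Step 4**
Reactants: 8 2,3,6-trihydroxy-4-(methoxymethoxy)-5-(3-methylbut-2-en-1-yl)benzaldehyde (used at once, under argon); 9 methyl α-bromophenylacetate (racemic)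
Product: 10 methyl 2-[2-formyl-3,6-dihydroxy-5-(methoxymethoxy)-4-(3-methylbut-2-en-1-yl)phenoxy]-2-phenylacetate (racemic)
Conditions: KHCO3 (1.1 equiv), DMF, rt, Ar
Reagents that add atoms: methyl α-bromophenylacetate, COC(=O)C(Br)c1ccccc1
Why: Williamson etherification of the monoanion: one equivalent of bicarbonate ionises the 2-OH of 8, whose anion is conjugated to the formyl group and hydrogen-bonded by the neighbouring 3-OH (the selectivity known for mono-alkylation of catechol aldehydes at the carbonyl-conjugated hydroxyl), while the 6-OH is shielded by the prenyl group; the new stereocentre forms as a racemate and is erased in step 5.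

**Step 5**
Reactants: 10 methyl 2-[2-formyl-3,6-dihydroxy-5-(methoxymethoxy)-4-(3-methylbut-2-en-1-yl)phenoxy]-2-phenylacetate
Product: 13 platanetin, via chromanedione keto tautomer 11 (not isolated), via 7-O-MOM-platanetin 12 (not isolated)
Conditions: 2-(pentafluorophenyl)-6,7-dihydro-5H-pyrrolo[2,1-c][1,2,4]triazol-2-ium BF4 (20 mol%), DBU (20 mol%), THF/MeOH 4:1, 45 °C, Ar; then HCl/MeOH (ca. 1 M), 45 °C
Reagents that add atoms: none
Why: Proposed new method: the triazolylidene adds to the formyl group of 10 to give the Breslow intermediate, an acyl anion equivalent at C4, which attacks the α-aryloxy ester carbonyl (C3) through a six-membered transition state, methoxide and then the carbene leave to give dione 11, and irreversible enolisation to the aromatic 3-hydroxy-4-pyranone 12 erases the stereocentre and drives the sequence, with methanol keeping the ester open against lactonisation onto the 8-OH; the closest known reactions are the carbene-catalysed intramolecular crossed aldehyde–ketone benzoin of 2-(2-oxoalkoxy)benzaldehydes to 3-hydroxychroman-4-ones and the intramolecular aldehyde–nitrile coupling to 3-aminochromones, and the methanolic HCl that follows is the usual MOM removal for prenylated polyphenols.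

**Compound list**
1 | 2,4,6-trihydroxybenzaldehyde | O=Cc1c(O)cc(O)cc1O | starting material
2 | prenyl bromide (1-bromo-3-methylbut-2-ene) | CC(C)=CCBr | starting material
3 | 2,4,6-trihydroxy-3-(3-methylbut-2-en-1-yl)benzaldehyde | O=Cc1c(O)cc(O)c(CC=C(C)C)c1O | intermediate
4 | chloromethyl methyl ether | COCCl | starting material
5 | 2,6-dihydroxy-4-(methoxymethoxy)-3-(3-methylbut-2-en-1-yl)benzaldehyde | O=Cc1c(O)cc(OCOC)c(CC=C(C)C)c1O | intermediate
6 | potassium nitrosodisulfonate (Fremy's salt) | [O]N(S(=O)(=O)[O-])S(=O)(=O)[O-].[K+].[K+] | starting material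
7 | 2-hydroxy-4-(methoxymethoxy)-5-(3-methylbut-2-en-1-yl)-3,6-dioxocyclohexa-1,4-diene-1-carbaldehyde | O=CC1=C(O)C(=O)C(OCOC)=C(CC=C(C)C)C1=O | intermediate
8 | 2,3,6-trihydroxy-4-(methoxymethoxy)-5-(3-methylbut-2-en-1-yl)benzaldehyde | O=Cc1c(O)c(O)c(OCOC)c(CC=C(C)C)c1O | intermediate
9 | methyl α-bromophenylacetate (racemic) | COC(=O)C(Br)c1ccccc1 | starting material
10 | methyl 2-[2-formyl-3,6-dihydroxy-5-(methoxymethoxy)-4-(3-methylbut-2-en-1-yl)phenoxy]-2-phenylacetate (racemic) | COC(=O)C(c1ccccc1)Oc1c(O)c(OCOC)c(CC=C(C)C)c(O)c1C=O | intermediate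
11 | 5,8-dihydroxy-7-(methoxymethoxy)-6-(3-methylbut-2-en-1-yl)-2-phenyl-2H-chromene-3,4-dione (racemic keto tautomer of 12) | COCOc1c(CC=C(C)C)c(O)c2C(=O)C(=O)C(c3ccccc3)Oc2c1O | intermediate
12 | 3,5,8-trihydroxy-7-(methoxymethoxy)-6-(3-methylbut-2-en-1-yl)-2-phenyl-4H-chromen-4-one (7-O-MOM-platanetin) | COCOc1c(CC=C(C)C)c(O)c2c(=O)c(O)c(-c3ccccc3)oc2c1O | intermediate
13 | platanetin, 3,5,7,8-tetrahydroxy-6-(3-methylbut-2-en-1-yl)-2-phenyl-4H-chromen-4-one (achiral) | CC(C)=CCc1c(O)c(O)c2oc(-c3ccccc3)c(O)c(=O)c2c1O | target

**Totals and risks**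
Total step count: 5. Longest linear sequence: 5 steps (1 to 13; the route is linear).

Most likely to fail, step 5 (carbene acyl-anion acylation of an ester). The aldehyde is electron-rich and flanked on both sides, a methyl ester is a modest electrophile, and a base-mediated five-ring aldol of the ester α-carbon onto the aldehyde can compete. The fallback replaces the catalytic acyl anion by a reductive ketyl umpolung and sets out from 10. The phenols are silylated in the flask (Me3SiCl, Et3N) and the aldehyde is reduced with SmI2 in THF/HMPA (or at a cathode in the presence of Me3SiCl, as in the known reductive coupling of aromatic carbonyl compounds with esters). The resulting α-oxido benzylic anion attacks the ester, and after loss of methoxide, mild acidic work-up and ketol tautomerisation this gives the dihydroflavonol 3,5,8-trihydroxy-7-(methoxymethoxy)-6-(3-methylbut-2-en-1-yl)-2-phenylchroman-4-one F1 (racemic, cis/trans mixture). Ag2O then oxidises ring A to the quinone 3-hydroxy-7-(methoxymethoxy)-6-(3-methylbut-2-en-1-yl)-2-phenyl-2,3-dihydro-4H-chromene-4,5,8-trione F2, in which the quinone serves as internal hydrogen acceptor: Et3N in THF under argon tautomerises it to the flavonol hydroquinone. The fallback comes back to the route at 12, which is deprotected with methanolic HCl as in the second stage of step 5.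

Second, step 3 (Teuber oxidation). The chelated, formyl-bearing phenol may react slowly with Fremy's salt, or the hydroxyquinone may be lost on work-up. The fallback changes from radical oxidation to an ionic oxygen transfer and sets out from 5. Dibenzoyl peroxide in CHCl3 at rt in the dark acylates the 6-OH to an aryl perester, which rearranges [3,3] to the only free ortho carbon and gives the catechol monobenzoate 3-formyl-2,4-dihydroxy-6-(methoxymethoxy)-5-(3-methylbut-2-en-1-yl)phenyl benzoate F3. Methanolysis (K2CO3, MeOH, 0 °C, Ar) removes the benzoate, and the fallback comes back to the route at 8.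

Third, step 4 (site of O-alkylation). Alkylation at the 3-OH or the 6-OH of 8 would give isomers that cannot close to the target. The fallback fixes the site by acylating first and closing a tether, and sets out from 8. α-Chlorophenylacetyl chloride with 2,6-lutidine in CH2Cl2 at −30 °C acylates the only hydroxyl not held by the formyl group, the 3-OH, to give 3-formyl-2,4-dihydroxy-6-(methoxymethoxy)-5-(3-methylbut-2-en-1-yl)phenyl 2-chloro-2-phenylacetate F4 (racemic). K2CO3 and catalytic NaI in MeCN then let the neighbouring 2-phenoxide, the only oxygen that can reach, displace chloride to give the lactone 6-hydroxy-8-(methoxymethoxy)-7-(3-methylbut-2-en-1-yl)-2-oxo-3-phenyl-2,3-dihydro-1,4-benzodioxine-5-carbaldehyde F5 (racemic). Methanolysis of this aryl lactone (MeOH, cat. K2CO3) opens it, and the fallback comes back to the route at 10.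

**Further compounds**
F1 | step 5 | 3,5,8-trihydroxy-7-(methoxymethoxy)-6-(3-methylbut-2-en-1-yl)-2-phenylchroman-4-one (racemic, cis/trans mixture) | COCOc1c(CC=C(C)C)c(O)c2C(=O)C(O)C(c3ccccc3)Oc2c1O
F2 | step 5 | 3-hydroxy-7-(methoxymethoxy)-6-(3-methylbut-2-en-1-yl)-2-phenyl-2,3-dihydro-4H-chromene-4,5,8-trione (racemic, cis/trans mixture) | COCOC1=C(CC=C(C)C)C(=O)C2=C(OC(c3ccccc3)C(O)C2=O)C1=O
F3 | step 3 | 3-formyl-2,4-dihydroxy-6-(methoxymethoxy)-5-(3-methylbut-2-en-1-yl)phenyl benzoate | O=C(Oc1c(O)c(C=O)c(O)c(CC=C(C)C)c1OCOC)c1ccccc1
F4 | step 4 | 3-formyl-2,4-dihydroxy-6-(methoxymethoxy)-5-(3-methylbut-2-en-1-yl)phenyl 2-chloro-2-phenylacetate (racemic) | O=C(Oc1c(O)c(C=O)c(O)c(CC=C(C)C)c1OCOC)C(Cl)c1ccccc1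
F5 | step 4 | 6-hydroxy-8-(methoxymethoxy)-7-(3-methylbut-2-en-1-yl)-2-oxo-3-phenyl-2,3-dihydro-1,4-benzodioxine-5-carbaldehyde (racemic) | O=Cc1c(O)c(CC=C(C)C)c(OCOC)c2OC(=O)C(c3ccccc3)Oc12
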